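**Strategy.** The route rests on disconnecting the C7–C8 bond of the cyclohexanone ring (C1, C5–C9) of the bicyclo[3.3.1]nonane-2,4,9-trione core: C8 is a gem-dimethyl quaternary carbon and C7 carries a CH2-linked prenyl group. In one operation, hydrogen-atom transfer to an isopropenyl group gives the C8 tertiary radical, which closes the six-membered ring onto an enal (6-exo) and sets C7 under control of a lavandulyl-type stereocentre that is later absorbed into bridgehead C1. The precursor is an acyclic (S)-configured isopropenyl/prenyl ketone with a tethered (E)-enal. Effenberger annulation anti to the C7 side chain, bridgehead geranylation and C3 aroylation complete the type B skeleton.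

Key step: step 6

Remark: core numbering is C1 = prenylated bridgehead, C2–C4 = three-carbon diketone bridge, C5 = geranylated bridgehead, C6 = CH2, C7 = CH(prenyl), C8 = CMe2, C9 = bridging ketone. The β-triketone is drawn as one enol tautomer. 3,4-Diacetoxybenzoic acid is taken as commercially available.

**Step 1**
Reactants: 1 (S)-4-benzyl-1,3-oxazolidin-2-one; 2 3-methylbut-2-enoyl chloride
Product: 3 (4S)-4-benzyl-3-(3-methylbut-2-enoyl)-1,3-oxazolidin-2-one
Conditions: n-BuLi, THF, −78 °C; then 2, −78 to 0 °C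
Reagents that add atoms: none
Why: N-acylation of the lithiated oxazolidinone by the acid chloride is the standard loading of the auxiliary and forms no stereocentre.

**Step 2**
Reactants: 3; 4 1-bromo-3-methylbut-2-ene (prenyl bromide)
Product: 5 (4S)-4-benzyl-3-[(2S)-5-methyl-2-(prop-1-en-2-yl)hex-4-enoyl]-1,3-oxazolidin-2-one
Conditions: NaN(SiMe3)2, THF, −78 °C; then 4, −78 to −40 °C
Reagents that add atoms: none
Why: γ-Deprotonation gives the chelated sodium dienolate, which is alkylated at the α-carbon on the face opposite the benzyl group (deconjugative Evans alkylation), setting the (S) centre that carries prenyl and isopropenyl.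

**Step 3**
Reactants: 5
Product: 6 (2S)-N-methoxy-N,5-dimethyl-2-(prop-1-en-2-yl)hex-4-enamide
Conditions: MeNH(OMe)·HCl, AlMe3, CH2Cl2, 0 °C to rt
Reagents that add atoms: N,O-dimethylhydroxylamine hydrochloride, CNOC.Cl
Why: Aluminium-amide transamination of the imide (Weinreb amide formation) attacks the exocyclic carbonyl under non-basic conditions, so the doubly activated α-hydrogen is not removed and the auxiliary is released.

**Step 4**
Reactants: 6; 7 2-(2-bromoethyl)-1,3-dioxolane
Product: 9 (4S)-1-(1,3-dioxolan-2-yl)-7-methyl-4-(prop-1-en-2-yl)oct-6-en-3-one, via 2-(1,3-dioxolan-2-yl)ethylmagnesium bromide 8 (not isolated)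
Conditions: Mg, THF, rt; then 6, THF, 0 °C; aq. NH4Cl
Reagents that add atoms: none
Why: Grignard addition to a Weinreb amide stops at the chelated tetrahedral intermediate and gives the ketone on work-up, and the low temperature disfavours enolization of the α-centre.

**Step 5**
Reactants: 9
Product: 11 (2E,7S)-10-methyl-6-oxo-7-(prop-1-en-2-yl)undeca-2,9-dienal, via keto aldehyde 10 (not isolated)
Conditions: PPTS, acetone/H2O, 50 °C; then Ph3P=CHCHO, toluene, 80 °C
Reagents that add atoms: (triphenylphosphoranylidene)acetaldehyde, O=CC=P(c1ccccc1)(c1ccccc1)c1ccccc1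
Why: Mild acid-catalysed acetal hydrolysis followed directly by Wittig olefination with the stabilised ylide should give the (E)-enal while leaving the ketone and its α-centre untouched.

**Step 6**
Reactants: 11
Product: 12 2-[(1R,3S)-2,2-dimethyl-3-(3-methylbut-2-en-1-yl)-4-oxocyclohexyl]acetaldehyde
Conditions: Fe(acac)3 (30 mol %), PhSiH3, EtOH, 50 °C
Reagents that add atoms: none
Why: Fe(acac)3/PhSiH3/EtOH generates an iron hydride that transfers a hydrogen atom to the CH2 terminus of the isopropenyl group, so the future C8 appears as a nucleophilic tertiary radical that adds to the β-carbon of the tethered enal (future C7), and the α-formyl radical is then reduced to the iron enolate and protonated. The closest known reaction type is the hydrogen-atom-transfer-initiated reductive olefin coupling (Mukaiyama-type hydrogen-atom transfer followed by Giese addition) in its intramolecular form, which is established for quaternary carbons and enal acceptors. The only ring closed is the cyclohexanone, by a 6-exo-trig radical cyclization. The new stereocentre (C1 of 12, the future C7) is controlled by the existing (S) centre next to the radical: in the chair-like transition state its prenyl group and the enal chain are both pseudo-equatorial, which should give the cis (1R,3S) isomer. The step needs chemoselectivity for the 1,1-disubstituted alkene over the trisubstituted prenyl alkene and over enal reduction, which faster hydrogen-atom transfer to the unhindered CH2 and fast intramolecular trapping should secure, and it needs 1,3-induction, backed up by chromatographic removal of any trans isomer before the relay centre is erased.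

**Step 7**
Reactants: 12
Product: 13 (2S,4R)-3,3-dimethyl-2,4-bis(3-methylbut-2-en-1-yl)cyclohexan-1-one
Conditions: i-PrPPh3I, n-BuLi, THF, 0 °C; then 12, −78 to 0 °C
Reagents that add atoms: isopropyltriphenylphosphonium iodide, CC(C)[P+](c1ccccc1)(c1ccccc1)c1ccccc1.[I-]
Why: Wittig olefination with the non-stabilised isopropylidene ylide is selective for the aldehyde over the hindered ketone and turns the CH2CHO arm into the C7 prenyl group without touching C4.

**Step 8**
Reactants: 13
Product: 14 trimethyl{[(4R)-3,3-dimethyl-2,4-bis(3-methylbut-2-en-1-yl)cyclohex-1-en-1-yl]oxy}silane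
Conditions: Me3SiCl, NaI, Et3N, MeCN, rt
Reagents that add atoms: chlorotrimethylsilane, C[Si](C)(C)Cl
Why: Thermodynamic silyl enol ether formation with Me3SiI made in the flask should give the more substituted enol silane, which erases the relay centre and leaves C4 as the only stereocentre.

**Step 9**
Reactants: 14; 15 propanedioyl dichloride (malonyl dichloride)
Product: 16 (1S,5R,7S)-4-hydroxy-8,8-dimethyl-1,7-bis(3-methylbut-2-en-1-yl)bicyclo[3.3.1]non-3-ene-2,9-dione (enol form of the 2,4,9-trione, bridgehead C5–H)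
Conditions: 15, CH2Cl2, −20 °C to rt; then KOH, BnEt3NCl, H2O, rt; aq. HCl
Reagents that add atoms: none
Why: Effenberger cyclization: C-acylation of the enol silane creates the quaternary C1, re-enolization toward the CH2 side and a second acylation close the bridge, and the two new bonds are necessarily cis-diaxial and form anti to the equatorial C7 prenyl group, which sets C1 and C5 and gives the 7-exo series.

**Step 10**
Reactants: 16
Product: 17 (1S,5R,7S)-4-methoxy-8,8-dimethyl-1,7-bis(3-methylbut-2-en-1-yl)bicyclo[3.3.1]non-3-ene-2,9-dione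
Conditions: Me2SO4, K2CO3, acetone, reflux
Reagents that add atoms: dimethyl sulfate, COS(=O)(=O)OC
Why: O-Alkylation of the potassium diketonate (vinylogous ester formation) should favour the less hindered oxygen remote from the quaternary bridgehead, and the regioisomer is separable and can be hydrolysed back to 16.

**Step 11**
Reactants: 17; 18 (2E)-1-bromo-3,7-dimethylocta-2,6-diene (geranyl bromide)
Product: 19 (1S,5R,7S)-5-[(2E)-3,7-dimethylocta-2,6-dien-1-yl]-4-methoxy-8,8-dimethyl-1,7-bis(3-methylbut-2-en-1-yl)bicyclo[3.3.1]non-3-ene-2,9-dione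
Conditions: LiN(iPr)2, THF, −78 °C; then 18, −78 °C to rt
Reagents that add atoms: none
Why: Bridgehead lithiation gives a pyramidal carbanion stabilised inductively by the C9 ketone and the electron-poor enol ether carbon, and its alkylation with the allylic bromide proceeds with retention enforced by the cage.

**Step 12**
Reactants: 20 3,4-diacetoxybenzoic acid
Product: 21 3,4-diacetoxybenzoyl chloride
Conditions: (COCl)2, DMF (cat.), CH2Cl2, 0 °C to rt
Reagents that add atoms: oxalyl chloride, O=C(Cl)C(Cl)=O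
Why: Acid chloride formation through the Vilsmeier-type chloroiminium intermediate leaves the aryl acetates intact.

**Step 13**
Reactants: 19; 21
Product: 22 (1R,5R,7S)-3-[3,4-bis(acetyloxy)benzoyl]-5-[(2E)-3,7-dimethylocta-2,6-dien-1-yl]-4-methoxy-8,8-dimethyl-1,7-bis(3-methylbut-2-en-1-yl)bicyclo[3.3.1]non-3-ene-2,9-dione
Conditions: Li(TMP) (lithium 2,2,6,6-tetramethylpiperidide), THF, −78 °C; then 21, −78 °C
Reagents that add atoms: none
Why: With both bridgeheads quaternary, the hindered amide base lithiates the vinylic C3–H of the β-methoxy enone and the vinyllithium is C-acylated by the acid chloride, which is far more electrophilic than the aryl acetates.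

**Step 14**
Reactants: 22
Product: 23 (1R,5R,7S)-3-(3,4-dihydroxybenzoyl)-5-[(2E)-3,7-dimethylocta-2,6-dien-1-yl]-4-hydroxy-8,8-dimethyl-1,7-bis(3-methylbut-2-en-1-yl)bicyclo[3.3.1]non-3-ene-2,9-dione (target, CNP0160101.4)
Conditions: LiOH, 1,4-dioxane/H2O, 90 °C, degassed; aq. HCl
Reagents that add atoms: lithium hydroxide, [Li+].[OH-]
Why: Hydroxide addition–elimination at the vinylogous ester and saponification of the two aryl acetates unveil the enolised triketone and the catechol, while the three stereocentres are quaternary or non-enolisable and cannot epimerise.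

**Compound list**

1 | (S)-4-benzyl-1,3-oxazolidin-2-one | O=C1N[C@@H](Cc2ccccc2)CO1 | starting material
2 | 3-methylbut-2-enoyl chloride | CC(C)=CC(Cl)=O | starting material
3 | (4S)-4-benzyl-3-(3-methylbut-2-enoyl)-1,3-oxazolidin-2-one | CC(C)=CC(=O)N1[C@@H](Cc2ccccc2)COC1=O | intermediate
4 | 1-bromo-3-methylbut-2-ene | CC(C)=CCBr | starting material
5 | (4S)-4-benzyl-3-[(2S)-5-methyl-2-(prop-1-en-2-yl)hex-4-enoyl]-1,3-oxazolidin-2-one | CC(C)=CC[C@@H](C(C)=C)C(=O)N1[C@@H](Cc2ccccc2)COC1=O | intermediate
6 | (2S)-N-methoxy-N,5-dimethyl-2-(prop-1-en-2-yl)hex-4-enamide | CC(C)=CC[C@@H](C(C)=C)C(=O)N(C)OC | intermediate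
7 | 2-(2-bromoethyl)-1,3-dioxolane | BrCCC1OCCO1 | starting material
8 | 2-(1,3-dioxolan-2-yl)ethylmagnesium bromide | Br[Mg]CCC1OCCO1 | intermediate (not isolated)
9 | (4S)-1-(1,3-dioxolan-2-yl)-7-methyl-4-(prop-1-en-2-yl)oct-6-en-3-one | CC(C)=CC[C@@H](C(C)=C)C(=O)CCC1OCCO1 | intermediate
10 | (5S)-8-methyl-4-oxo-5-(prop-1-en-2-yl)non-7-enal | CC(C)=CC[C@@H](C(C)=C)C(=O)CCC=O | intermediate (not isolated)
11 | (2E,7S)-10-methyl-6-oxo-7-(prop-1-en-2-yl)undeca-2,9-dienal | CC(C)=CC[C@@H](C(C)=C)C(=O)CC/C=C/C=O | intermediate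
12 | 2-[(1R,3S)-2,2-dimethyl-3-(3-methylbut-2-en-1-yl)-4-oxocyclohexyl]acetaldehyde | O=C1CC[C@H](CC=O)C(C)(C)[C@@H]1CC=C(C)C | intermediate
13 | (2S,4R)-3,3-dimethyl-2,4-bis(3-methylbut-2-en-1-yl)cyclohexan-1-one | O=C1CC[C@H](CC=C(C)C)C(C)(C)[C@@H]1CC=C(C)C | intermediate
14 | trimethyl{[(4R)-3,3-dimethyl-2,4-bis(3-methylbut-2-en-1-yl)cyclohex-1-en-1-yl]oxy}silane | C[Si](C)(C)OC1=C(CC=C(C)C)C(C)(C)[C@@H](CC=C(C)C)CC1 | intermediate
15 | propanedioyl dichloride | O=C(Cl)CC(Cl)=O | starting material
16 | (1S,5R,7S)-4-hydroxy-8,8-dimethyl-1,7-bis(3-methylbut-2-en-1-yl)bicyclo[3.3.1]non-3-ene-2,9-dione | [C@@H]12C[C@H](CC=C(C)C)C(C)(C)[C@@](CC=C(C)C)(C(=O)C=C1O)C2=O | intermediate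
17 | (1S,5R,7S)-4-methoxy-8,8-dimethyl-1,7-bis(3-methylbut-2-en-1-yl)bicyclo[3.3.1]non-3-ene-2,9-dione | [C@@H]12C[C@H](CC=C(C)C)C(C)(C)[C@@](CC=C(C)C)(C(=O)C=C1OC)C2=O | intermediate
18 | (2E)-1-bromo-3,7-dimethylocta-2,6-diene | CC(C)=CCC/C(C)=C/CBr | starting material
19 | (1S,5R,7S)-5-[(2E)-3,7-dimethylocta-2,6-dien-1-yl]-4-methoxy-8,8-dimethyl-1,7-bis(3-methylbut-2-en-1-yl)bicyclo[3.3.1]non-3-ene-2,9-dione | CC(C)=CCC/C(C)=C/C[C@@]12C[C@H](CC=C(C)C)C(C)(C)[C@@](CC=C(C)C)(C(=O)C=C1OC)C2=O | intermediate
20 | 3,4-diacetoxybenzoic acid | CC(=O)Oc1ccc(cc1OC(C)=O)C(O)=O | starting material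
21 | 3,4-diacetoxybenzoyl chloride | CC(=O)Oc1ccc(cc1OC(C)=O)C(Cl)=O | intermediate
22 | (1R,5R,7S)-3-[3,4-bis(acetyloxy)benzoyl]-5-[(2E)-3,7-dimethylocta-2,6-dien-1-yl]-4-methoxy-8,8-dimethyl-1,7-bis(3-methylbut-2-en-1-yl)bicyclo[3.3.1]non-3-ene-2,9-dione | CC(C)=CCC/C(C)=C/C[C@@]12C[C@H](CC=C(C)C)C(C)(C)[C@@](CC=C(C)C)(C(=O)C(C(=O)c3ccc(OC(C)=O)c(OC(C)=O)c3)=C1OC)C2=O | intermediate
23 | (1R,5R,7S)-3-(3,4-dihydroxybenzoyl)-5-[(2E)-3,7-dimethylocta-2,6-dien-1-yl]-4-hydroxy-8,8-dimethyl-1,7-bis(3-methylbut-2-en-1-yl)bicyclo[3.3.1]non-3-ene-2,9-dione | CC(C)=CCC/C(C)=C/C[C@@]12C[C@H](CC=C(C)C)C(C)(C)[C@@](CC=C(C)C)(C(=O)C(C(=O)c3ccc(O)c(O)c3)=C1O)C2=O | target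

Total step count: 14. Longest linear sequence: 13 steps (steps 1 to 11, 13 and 14).

**Steps most likely to fail**

Step 6. Hydrogen-atom transfer may also occur at the trisubstituted prenyl double bond, leading to olefin isomerisation or cyclization onto the isopropenyl group, and the 1,3-induction from the relay centre may be incomplete. Fallback: starting from 11, the prenyl alkene is masked before the radical step. Epoxidation with mCPBA (NaHCO3, CH2Cl2, −20 °C) should select the more electron-rich trisubstituted alkene and give the epoxy enal (2E,7S)-8-(3,3-dimethyloxiran-2-yl)-6-oxo-7-(prop-1-en-2-yl)oct-2-enal F1. The same Fe(acac)3/PhSiH3 cyclization, now with a single electron-rich alkene, should give 2-[(1R,3S)-3-[(3,3-dimethyloxiran-2-yl)methyl]-2,2-dimethyl-4-oxocyclohexyl]acetaldehyde F2. Deoxygenation with CH3ReO3 (cat.) and PPh3 in benzene restores the alkene and rejoins the route at 12.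

Step 9. The double acylation may stall after the first bond at the hindered carbon, divert into O-acylation (fused hydroxypyranone), or suffer HCl addition to the prenyl alkenes.

Step 11. Deprotonation may occur at the vinylic C3–H instead of the bridgehead, or the bridgehead anion may be too weakly nucleophilic toward geranyl bromide. Fallback: starting from 13, geranyl is installed before the annulation. LiN(iPr)2 and 18 alkylate the kinetic enolate on the CH2 side to give (2S,4S)-6-[(2E)-3,7-dimethylocta-2,6-dien-1-yl]-3,3-dimethyl-2,4-bis(3-methylbut-2-en-1-yl)cyclohexan-1-one F3 (C6 epimers, both usable). Thermodynamic silylation (Me3SiCl, NaI, Et3N) gives trimethyl({(4S)-6-[(2E)-3,7-dimethylocta-2,6-dien-1-yl]-3,3-dimethyl-2,4-bis(3-methylbut-2-en-1-yl)cyclohex-1-en-1-yl}oxy)silane F4. The α,α'-annulation with 15 followed by KOH then forms both quaternary bridgeheads at once and gives (1S,5R,7S)-5-[(2E)-3,7-dimethylocta-2,6-dien-1-yl]-4-hydroxy-8,8-dimethyl-1,7-bis(3-methylbut-2-en-1-yl)bicyclo[3.3.1]non-3-ene-2,9-dione F5. O-Methylation (Me2SO4, K2CO3) rejoins the route at 19.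

**Further compounds**

F1 | step 6 | (2E,7S)-8-(3,3-dimethyloxiran-2-yl)-6-oxo-7-(prop-1-en-2-yl)oct-2-enal | CC1(C)OC1C[C@@H](C(C)=C)C(=O)CC/C=C/C=O
F2 | step 6 | 2-[(1R,3S)-3-[(3,3-dimethyloxiran-2-yl)methyl]-2,2-dimethyl-4-oxocyclohexyl]acetaldehyde | O=C1CC[C@H](CC=O)C(C)(C)[C@@H]1CC1OC1(C)C
F3 | step 11 | (2S,4S)-6-[(2E)-3,7-dimethylocta-2,6-dien-1-yl]-3,3-dimethyl-2,4-bis(3-methylbut-2-en-1-yl)cyclohexan-1-one | O=C1C(C/C=C(C)/CCC=C(C)C)C[C@H](CC=C(C)C)C(C)(C)[C@@H]1CC=C(C)C
F4 | step 11 | trimethyl({(4S)-6-[(2E)-3,7-dimethylocta-2,6-dien-1-yl]-3,3-dimethyl-2,4-bis(3-methylbut-2-en-1-yl)cyclohex-1-en-1-yl}oxy)silane | C[Si](C)(C)OC1=C(CC=C(C)C)C(C)(C)[C@@H](CC=C(C)C)CC1C/C=C(C)/CCC=C(C)C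
F5 | step 11 | (1S,5R,7S)-5-[(2E)-3,7-dimethylocta-2,6-dien-1-yl]-4-hydroxy-8,8-dimethyl-1,7-bis(3-methylbut-2-en-1-yl)bicyclo[3.3.1]non-3-ene-2,9-dione | CC(C)=CCC/C(C)=C/C[C@@]12C[C@H](CC=C(C)C)C(C)(C)[C@@](CC=C(C)C)(C(=O)C=C1O)C2=O
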